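A living end J at 40 °C lasts 29.8 s on average before it passes into the dead species E, with first-order constant k_t. L adds to D with constant k_i, giving J and the first unit of G. J then turns D into G (propagation, k_p) and G back into D (depropagation, k_dp), and G above 0.72 M crystallises as Q. The flasks differ in temperature.

| flask | D | L | temperature | time |
|---|---|---|---|---|
| autumn | 0.80 M | 8.0 mM | 15 °C | 50 min |
| dawn | 0.80 M | 8.0 mM | −10 °C | 50 min |
| dusk | 0.80 M | 8.0 mM | 40 °C | 50 min |
| spring | 0.80 M | 8.0 mM | −35 °C | 50 min |

1. the best flask by amount of G, in percent of the D charged; "all alike" if 1.5 percentage points covers them all (autumn / dawn / dusk / spring / all alike)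
2. amount of G at the end, in percent of the D charged, autumn
3. amount of G at the end, in percent of the D charged, dawn
4. amount of G at the end, in percent of the D charged, dusk
5. amount of G at the end, in percent of the D charged, spring

- amounts and yields of G count Q too
- given per volume of solution although it is solid: Q
- the constants hold at 40 °C; other temperatures follow from the activation energies

    D + L → J + G (k1 = 0.0200 M⁻¹ s⁻¹, Ea1 = 64.0 kJ mol⁻¹)
    Q ⇌ G, rate k2*(cs2 - [G]) while solid is left; crystals form when [G] > cs2 (cs2 = 0.72 M, k2 = 0.296 s⁻¹)
    G + J → D + J, rate k3*[J] as long as [G] is above zero (k3 = 0.184 s⁻¹, Ea3 = 87.0 kJ mol⁻¹)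
    J → E (k4 = 0.0336 s⁻¹, Ea4 = 91.0 kJ mol⁻¹)
    D + J → G + J, rate k5*[J]*[D] (k5 = 2.53 M⁻¹ s⁻¹, Ea5 = 50.0 kJ mol⁻¹)
    (constants at 40 °C)

The dusk flask looks safe at first sight. In that flask the two chain steps balance at the equilibrium concentration of D, D_eq = k_dp/k_p = 0.0727 M, which is 9.09 % of the D charge c_D. With the L charge c_L present as J, D relaxes towards D_eq with a time constant 1/(k_p c_L) = 49.4 s, against a run of 50 min. Yet the dusk flask is reckoned here to stop far short of D_eq.

The run length is the wrong comparison, because J lives a shorter time than that time constant. At the charged D, L is consumed on a time scale of 62.5 s, far shorter than the run, so the time integral of [J] comes to c_L/k_t. That integral gives Λ = k_p c_L/k_t = 0.602, the reach: the propagation constant times the time integral of [J], which counts the e-foldings of the distance [D] − D_eq that the ends deliver. Then [D] ends at D_eq + (c_D − D_eq)e^(−Λ) = 0.471 M, and with the units made by initiation, G comes to 42.1 % at dusk.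

Step 1 runs 2300 times faster in the dusk flask than in the spring flask. With a = k_i[D], the integral becomes c_L(t − (1 − e^(−at))/a) while J survives, and a depends on the D that the reckoning itself returns. This reckoning stops at dusk and names no best flask.

The forecast names autumn as best, with 83.5 % there, 24 % at dawn, 42 % at dusk and 0.17 % in spring; its ground is “The living ends set everything”. The simulation gives autumn as best, with 83.9 % there, 24.7 % at dawn, 41.8 % at dusk and 0.169 % in spring.

The spring flask moved to −10 °C takes the slow-L form, with k_p = 0.0658 M⁻¹ s⁻¹, k_i = 1.87 × 10⁻⁴ M⁻¹ s⁻¹ and D_eq = 0.00489 M. J there outlasts the run. With [D] at its charge, Λ = 0.307, against 0.602 at dusk. Putting the mean of the charge and the D found back in gives a = 1.30 × 10⁻⁴ s⁻¹, so Λ = 0.272 and G is 23.7 %. That neighbour flask ends with G at 24.7 % and L at 67 % of its charge.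

The rate constants belong to no real substance; the rest is arithmetic.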